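**Retrosynthetic overview**

1. Target 14 ⇐ allylic alcohol 13 (MnO2) ⇐ isopropenyl acetate 12 (Riley oxidation) ⇐ alcohol 11 (acetylation) ⇐ alkenylboronate 10 (Suzuki–Miyaura methylation). The enal and the C3 acetate come last because they make C3–O and C2–H labile.
2. Key disconnection, C2–C3 with a C–B bond at the central carbon: 10 ⇐ aldehyde/aryloxyallene 8 + B2pin2, by a copper-catalysed enantioselective borylative allene–aldehyde cyclisation that closes the dihydrofuran ring and sets C2 and C3 (cis, 2S,3S) together.
3. Enabling feature: C3 is a carbinol carbon on benzene carbon C3a, ortho to C7a–O1, and C2 carries O1 and a 1,1-disubstituted vinyl group. C2, the quaternary sp2 carbon and the exocyclic CH2 are therefore the three carbons of an allene bound to O1, and C3 is an ortho aldehyde.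
4. 8 ⇐ 5-acetylsalicylaldehyde 1 + propargyl bromide 2 + tigloyl chloride 7, by O-propargylation, asymmetric transfer hydrogenation (sets the (R)-carbinol), propargyl-to-allenyl isomerisation, selective reoxidation of the primary alcohol, and tigloylation.
5. Ring order: the benzene ring is bought with 1; the dihydrofuran ring is the only ring made and is closed in step 6.

Key step: step 6

Assumption: 1 is taken as a catalogue compound, and because the sense of induction in step 6 cannot be fixed on paper, the bisphosphine is defined as whichever antipode gives the (2S,3S) ring series.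

**Route**

Step 1
Reactants: 1 5-acetyl-2-hydroxybenzaldehyde; 2 propargyl bromide (3-bromoprop-1-yne)
Product: 3 5-acetyl-2-(prop-2-yn-1-yloxy)benzaldehyde
Conditions: K2CO3, DMF, rt
Reagents that add atoms: propargyl bromide 2, C#CCBr
Why: Williamson etherification of the acidic salicylaldehyde phenol with a primary propargylic bromide is a routine SN2 O-alkylation, and capping O1 first means no benzylic oxygen function ever sits ortho or para to a free phenoxide (no quinone methide pathways); no stereocentre is formed.

Step 2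
Reactants: 3 5-acetyl-2-(prop-2-yn-1-yloxy)benzaldehyde
Product: 4 (1R)-1-[3-(hydroxymethyl)-4-(prop-2-yn-1-yloxy)phenyl]ethan-1-ol
Conditions: RuCl(p-cymene)[(R,R)-TsDPEN] (1 mol %), HCO2H/Et3N (5:2), CH2Cl2, rt
Reagents that add atoms: none
Why: Noyori asymmetric transfer hydrogenation (outer-sphere Ru–H/N–H delivery) reduces the aldehyde to the primary alcohol and the aryl methyl ketone to the secondary alcohol in one operation, the (R,R)-catalyst being expected to give the (R)-1-arylethanol as it does with acetophenone, while the remote alkyne is not a substrate for this C=O-selective reduction.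

Step 3
Reactants: 4 (1R)-1-[3-(hydroxymethyl)-4-(prop-2-yn-1-yloxy)phenyl]ethan-1-ol
Product: 5 (1R)-1-[3-(hydroxymethyl)-4-(propa-1,2-dien-1-yloxy)phenyl]ethan-1-ol
Conditions: KOtBu (2.5 equiv), THF, 0 °C to rt; H2O quench; Et3N-buffered silica
Reagents that add atoms: none
Why: Base-mediated propargyl–allenyl prototropic isomerisation of aryl propargyl ethers stops at the aryloxyallene under these mild conditions, and it is run at the diol stage where no carbonyl or ester can be enolised or attacked; the carbinol stereocentre has no acidic C–H and is untouched.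

Step 4
Reactants: 5 (1R)-1-[3-(hydroxymethyl)-4-(propa-1,2-dien-1-yloxy)phenyl]ethan-1-ol
Product: 6 5-[(1R)-1-hydroxyethyl]-2-(propa-1,2-dien-1-yloxy)benzaldehyde
Conditions: Cu(MeCN)4OTf (5 mol %), 2,2'-bipyridine (5 mol %), TEMPO (5 mol %), N-methylimidazole (10 mol %), air, MeCN, rt
Reagents that add atoms: none
Why: The copper/TEMPO aerobic alcohol oxidation is strongly selective for unhindered primary (here benzylic) over secondary alcohols and runs under neutral to slightly basic conditions that spare the acid-labile allenyl ether; the stereocentre is not involved.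

Step 5
Reactants: 6 5-[(1R)-1-hydroxyethyl]-2-(propa-1,2-dien-1-yloxy)benzaldehyde; 7 tigloyl chloride ((2E)-2-methylbut-2-enoyl chloride)
Product: 8 (1R)-1-[3-formyl-4-(propa-1,2-dien-1-yloxy)phenyl]ethyl (2E)-2-methylbut-2-enoate
Conditions: Et3N, DMAP (cat.), CH2Cl2, 0 °C
Reagents that add atoms: tigloyl chloride 7, C/C=C(\C)C(=O)Cl
Why: DMAP-catalysed O-acylation of the secondary benzylic alcohol breaks no C–O bond, so the (R)-configuration is retained, and the thermodynamically preferred E geometry of the tigloyl unit is kept under these mild basic conditions.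

Step 6
Reactants: 8 (1R)-1-[3-formyl-4-(propa-1,2-dien-1-yloxy)phenyl]ethyl (2E)-2-methylbut-2-enoate
Product: 10 (1R)-1-{(2S,3S)-3-hydroxy-2-[1-(4,4,5,5-tetramethyl-1,3,2-dioxaborolan-2-yl)ethenyl]-2,3-dihydro-1-benzofuran-5-yl}ethyl (2E)-2-methylbut-2-enoate, via O-boryl ether 9 (not isolated)
Conditions: CuCl (5 mol %), DTBM-SEGPHOS (6 mol %, the antipode that leads to the 2S,3S series), NaOtBu (15 mol %), B2pin2 (1.2 equiv), THF, 0 °C; then H2O
Reagents that add atoms: bis(pinacolato)diboron, CC1(C)OB(B2OC(C)(C)C(C)(C)O2)OC1(C)C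
Why: The ligated L*Cu–Bpin formed from L*Cu–OtBu and B2pin2 adds across the terminal C=C of the aryloxyallene on the side away from OAr, placing boron on the central carbon and giving a (Z)-2-boryl-3-aryloxyallylcopper, whose γ-carbon (the future C2) adds to the ortho aldehyde through a closed six-membered chair transition state, after which σ-bond metathesis of the copper alkoxide with B2pin2 releases O-boryl ether 9 and regenerates the catalyst. The closest known reaction type is the copper-catalysed enantioselective coupling of allenes, B2pin2 and aldehydes or ketones, including its intramolecular borylative cyclisations of allene-tethered ketones to cis alkenylboronate alcohols. The dihydrofuran ring closes by C2–C3 bond formation in the 5-exo-trig mode, the carbonyl oxygen staying outside the ring. C2 and C3 are set together: the cis relationship follows from the Z allyl geometry and the chair transition state (axial O1 on the γ-carbon, equatorial C3a on the carbonyl carbon, so the three-atom C3a–C7a–O1 tether places the new hydroxyl and the borylvinyl group on the same face), and the absolute (2S,3S) configuration is set by the chiral bisphosphine on copper, the remote (R)-centre being too distant to interfere. The step needs borylcupration of the allene in preference to the aldehyde and the tiglate, and γ- rather than α-attack (five- versus seven-membered ring); allenes are the fastest partners for Cu–B insertion, no protic additive is present to turn over conjugate borylation of the trisubstituted enoate, and only the five-membered closure fits the cyclic transition state allowed by the tether.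

Step 7
Reactants: 10 (1R)-1-{(2S,3S)-3-hydroxy-2-[1-(4,4,5,5-tetramethyl-1,3,2-dioxaborolan-2-yl)ethenyl]-2,3-dihydro-1-benzofuran-5-yl}ethyl (2E)-2-methylbut-2-enoate
Product: 11 (1R)-1-[(2S,3S)-3-hydroxy-2-(prop-1-en-2-yl)-2,3-dihydro-1-benzofuran-5-yl]ethyl (2E)-2-methylbut-2-enoate
Conditions: MeI, Pd(dppf)Cl2 (5 mol %), K3PO4, THF/H2O, 40 °C
Reagents that add atoms: iodomethane, CI
Why: Suzuki–Miyaura cross-coupling of the 1,1-disubstituted alkenylboronate with iodomethane replaces boron by methyl at the same sp2 carbon without touching either ring stereocentre, and the mild phosphate base should leave the tiglate and the free cis alcohol intact.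

Step 8
Reactants: 11 (1R)-1-[(2S,3S)-3-hydroxy-2-(prop-1-en-2-yl)-2,3-dihydro-1-benzofuran-5-yl]ethyl (2E)-2-methylbut-2-enoate
Product: 12 (1R)-1-[(2S,3S)-3-acetoxy-2-(prop-1-en-2-yl)-2,3-dihydro-1-benzofuran-5-yl]ethyl (2E)-2-methylbut-2-enoate
Conditions: Ac2O, pyridine, DMAP (cat.), CH2Cl2, 0 °C to rt
Reagents that add atoms: acetic anhydride, CC(=O)OC(C)=O
Why: DMAP-catalysed O-acetylation proceeds with retention at C3 and is done before the aldehyde exists, so the cis hydroxyl can never close onto it as a lactol.

Step 9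
Reactants: 12 (1R)-1-[(2S,3S)-3-acetoxy-2-(prop-1-en-2-yl)-2,3-dihydro-1-benzofuran-5-yl]ethyl (2E)-2-methylbut-2-enoate
Product: 13 (1R)-1-[(2S,3S)-3-acetoxy-2-(3-hydroxyprop-1-en-2-yl)-2,3-dihydro-1-benzofuran-5-yl]ethyl (2E)-2-methylbut-2-enoate
Conditions: SeO2 (30 mol %), tBuOOH (3 equiv), CH2Cl2, rt
Reagents that add atoms: selenium dioxide, O=[Se]=O; tert-butyl hydroperoxide, CC(C)(C)OO
Why: Riley allylic oxidation (ene reaction of SeO2, then [2,3]-sigmatropic shift) of a 1,1-disubstituted alkene is expected to occur at the methyl group rather than the C2 methine, as is known for 2-isopropenyl-2,3-dihydrobenzofurans, while the electron-poor tiglate alkene should not react; no stereocentre is involved, and any 14 formed by over-oxidation is simply carried forward.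

Step 10
Reactants: 13 (1R)-1-[(2S,3S)-3-acetoxy-2-(3-hydroxyprop-1-en-2-yl)-2,3-dihydro-1-benzofuran-5-yl]ethyl (2E)-2-methylbut-2-enoate
Product: 14 (1R)-1-[(2S,3S)-3-acetoxy-2-(3-oxoprop-1-en-2-yl)-2,3-dihydro-1-benzofuran-5-yl]ethyl (2E)-2-methylbut-2-enoate
Conditions: MnO2 (activated, excess), CH2Cl2, rt
Reagents that add atoms: none
Why: Allylic alcohol oxidation with activated MnO2 acts only on the primary allylic alcohol, and its neutral heterogeneous conditions avoid loss of acetic acid from C3 (aromatisation to the benzofuran) and epimerisation at C2.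

**Compound list**

1 | 5-acetyl-2-hydroxybenzaldehyde | CC(=O)c1ccc(O)c(C=O)c1 | starting material
2 | propargyl bromide (3-bromoprop-1-yne) | C#CCBr | starting material
3 | 5-acetyl-2-(prop-2-yn-1-yloxy)benzaldehyde | CC(=O)c1ccc(OCC#C)c(C=O)c1 | intermediate
4 | (1R)-1-[3-(hydroxymethyl)-4-(prop-2-yn-1-yloxy)phenyl]ethan-1-ol | C#CCOc1ccc([C@@H](C)O)cc1CO | intermediate
5 | (1R)-1-[3-(hydroxymethyl)-4-(propa-1,2-dien-1-yloxy)phenyl]ethan-1-ol | C=C=COc1ccc([C@@H](C)O)cc1CO | intermediate
6 | 5-[(1R)-1-hydroxyethyl]-2-(propa-1,2-dien-1-yloxy)benzaldehyde | C=C=COc1ccc([C@@H](C)O)cc1C=O | intermediate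
7 | tigloyl chloride, (2E)-2-methylbut-2-enoyl chloride | C/C=C(\C)C(=O)Cl | starting material
8 | (1R)-1-[3-formyl-4-(propa-1,2-dien-1-yloxy)phenyl]ethyl (2E)-2-methylbut-2-enoate | C=C=COc1ccc([C@@H](C)OC(=O)/C(C)=C/C)cc1C=O | intermediate
9 | (1R)-1-{(2S,3S)-3-[(4,4,5,5-tetramethyl-1,3,2-dioxaborolan-2-yl)oxy]-2-[1-(4,4,5,5-tetramethyl-1,3,2-dioxaborolan-2-yl)ethenyl]-2,3-dihydro-1-benzofuran-5-yl}ethyl (2E)-2-methylbut-2-enoate | C=C(B3OC(C)(C)C(C)(C)O3)[C@@H]1Oc2ccc([C@@H](C)OC(=O)/C(C)=C/C)cc2[C@@H]1OB4OC(C)(C)C(C)(C)O4 | intermediate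
10 | (1R)-1-{(2S,3S)-3-hydroxy-2-[1-(4,4,5,5-tetramethyl-1,3,2-dioxaborolan-2-yl)ethenyl]-2,3-dihydro-1-benzofuran-5-yl}ethyl (2E)-2-methylbut-2-enoate | C=C(B3OC(C)(C)C(C)(C)O3)[C@@H]1Oc2ccc([C@@H](C)OC(=O)/C(C)=C/C)cc2[C@@H]1O | intermediate
11 | (1R)-1-[(2S,3S)-3-hydroxy-2-(prop-1-en-2-yl)-2,3-dihydro-1-benzofuran-5-yl]ethyl (2E)-2-methylbut-2-enoate | C=C(C)[C@@H]1Oc2ccc([C@@H](C)OC(=O)/C(C)=C/C)cc2[C@@H]1O | intermediate
12 | (1R)-1-[(2S,3S)-3-acetoxy-2-(prop-1-en-2-yl)-2,3-dihydro-1-benzofuran-5-yl]ethyl (2E)-2-methylbut-2-enoate | C=C(C)[C@@H]1Oc2ccc([C@@H](C)OC(=O)/C(C)=C/C)cc2[C@@H]1OC(C)=O | intermediate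
13 | (1R)-1-[(2S,3S)-3-acetoxy-2-(3-hydroxyprop-1-en-2-yl)-2,3-dihydro-1-benzofuran-5-yl]ethyl (2E)-2-methylbut-2-enoate | C=C(CO)[C@@H]1Oc2ccc([C@@H](C)OC(=O)/C(C)=C/C)cc2[C@@H]1OC(C)=O | intermediate
14 | (1R)-1-[(2S,3S)-3-acetoxy-2-(3-oxoprop-1-en-2-yl)-2,3-dihydro-1-benzofuran-5-yl]ethyl (2E)-2-methylbut-2-enoate (CNP0294391.6) | C=C(C=O)[C@@H]1Oc2ccc([C@@H](C)OC(=O)/C(C)=C/C)cc2[C@@H]1OC(C)=O | target

**Step count and risks**

Total step count: 10. Longest linear sequence: 10 steps (1 to 14; 2 and 7 are bought reagents that join a linear route).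

Steps most likely to fail:

Step 6. The cyclisation may suffer from poor facial selectivity at the aldehyde with the chosen ligand, or from competing 1,2-borylation of the aldehyde or conjugate borylation of the tiglate before the allene is engaged. The fallback sets out from 8 and returns at 11, so step 7 is no longer needed. Nickel-catalysed alkylative cyclisation of the allenyl aldehyde 8 with Me2Zn (Ni(COD)2 cat., THF, 0 °C) is a known cis-selective way to put a methyl group on the central allene carbon while closing the ring. Without a chiral ligand it should give 11 together with its ring-antipodal (2R,3R) cis isomer F1. Oxidation of the mixture with Dess–Martin periodinane/NaHCO3 should converge both to the 3-ketone F2, whose C2 centre is configurationally labile. Transfer hydrogenation of F2 with RuCl(p-cymene)[(R,R)-TsDPEN] in HCO2H/Et3N under dynamic kinetic resolution should then return 11. Hydride attacks anti to the isopropenyl group (cis product), and the catalyst has the same sense of induction as in step 2 (C3a as the aryl group), which corresponds to 3S.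

Step 9. The selenium ene reaction may abstract the C2 methine hydrogen instead of a methyl hydrogen, or the seleninic acid medium may promote loss of acetic acid from C3. The fallback sets out from 12 and returns at 14. Dye-sensitised photo-oxygenation (O2, tetraphenylporphyrin, visible light, CH2Cl2, 0 °C; Schenck ene reaction) of the isopropenyl group should give the primary allylic hydroperoxide F3 under neutral conditions. Dehydration of F3 with Ac2O/pyridine (Kornblum–DeLaMare-type) should give the enal 14 directly.

Step 7. The alkenylpalladium intermediate may undergo protodeboronation or β-aryloxy elimination (opening of the new ring) faster than methyl transfer. The fallback sets out from 10 and returns at 13, bypassing steps 8 and 9 and avoiding any alkenyl–palladium species. Compound 10 is acetylated (Ac2O, pyridine, DMAP) to the boronate acetate F4. Matteson homologation of F4 with LiCH2Cl generated in situ (BrCH2Cl, nBuLi, THF, −78 °C to rt) should insert a CH2 group into the C–B bond to give the allylboronate F5. Oxidation of F5 with NaBO3·4H2O in THF/H2O should give the allylic alcohol 13.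

Further compounds
F1 | step 6 | (1R)-1-[(2R,3R)-3-hydroxy-2-(prop-1-en-2-yl)-2,3-dihydro-1-benzofuran-5-yl]ethyl (2E)-2-methylbut-2-enoate | C=C(C)[C@H]1Oc2ccc([C@@H](C)OC(=O)/C(C)=C/C)cc2[C@H]1O
F2 | step 6 | (1R)-1-[3-oxo-2-(prop-1-en-2-yl)-2,3-dihydro-1-benzofuran-5-yl]ethyl (2E)-2-methylbut-2-enoate (C2 labile) | C=C(C)C1Oc2ccc([C@@H](C)OC(=O)/C(C)=C/C)cc2C1=O
F3 | step 9 | (1R)-1-[(2S,3S)-3-acetoxy-2-(3-hydroperoxyprop-1-en-2-yl)-2,3-dihydro-1-benzofuran-5-yl]ethyl (2E)-2-methylbut-2-enoate | C=C(COO)[C@@H]1Oc2ccc([C@@H](C)OC(=O)/C(C)=C/C)cc2[C@@H]1OC(C)=O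
F4 | step 7 | (1R)-1-{(2S,3S)-3-acetoxy-2-[1-(4,4,5,5-tetramethyl-1,3,2-dioxaborolan-2-yl)ethenyl]-2,3-dihydro-1-benzofuran-5-yl}ethyl (2E)-2-methylbut-2-enoate | C=C(B3OC(C)(C)C(C)(C)O3)[C@@H]1Oc2ccc([C@@H](C)OC(=O)/C(C)=C/C)cc2[C@@H]1OC(C)=O
F5 | step 7 | (1R)-1-{(2S,3S)-3-acetoxy-2-[3-(4,4,5,5-tetramethyl-1,3,2-dioxaborolan-2-yl)prop-1-en-2-yl]-2,3-dihydro-1-benzofuran-5-yl}ethyl (2E)-2-methylbut-2-enoate | C=C(CB3OC(C)(C)C(C)(C)O3)[C@@H]1Oc2ccc([C@@H](C)OC(=O)/C(C)=C/C)cc2[C@@H]1OC(C)=O
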